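The constants at 100 °C pull two ways: the turning of starting material into target has the larger rate constant, 13.4 h⁻¹ against 8.20 h⁻¹ for its turning into isomer of the product A, but isomer of the product A has the larger equilibrium constant, 6.42 against 0.496. This is kinetic against thermodynamic control, and two chemists dispute it over these flasks.

- Sunday's: starting material 0.050 M; protic impurity 5.00 mM; temperature 100 °C; time 2.5 h
- Friday's: starting material 0.050 M; protic impurity 5.00 mM; temperature 120 °C; time 2.5 h

- which of these there is most of at the end, counted by the starting material in it, Sunday's (starting material / target / isomer of the product A / isomer of the product B)
- which of these there is most of at the end, counted by the starting material in it, Friday's (starting material / target / isomer of the product A / isomer of the product B)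
- how much there is at the end of the one of these that leads, in percent of the starting material charged: Sunday's
- how much there is at the end of the one of these that leads, in percent of the starting material charged: Friday's

- percentages count the starting material that a species holds: one idle adduct counts as two
- target is meant together with its idle adduct
- constants are those at 100 °C; use the activation energies and enthalpies for any other temperature
- in an amount of target, one idle adduct counts as one target

    starting material + target ⇌ idle adduct, settled at all times (K1 = 38.7 M⁻¹, ΔH1 = −3.00 kJ mol⁻¹)
    starting material + protic impurity → quenched substrate (k2 = 5.79 M⁻¹ h⁻¹, Ea2 = 75.0 kJ mol⁻¹)
    starting material ⇌ isomer of the product A (K3 = 6.42, k3 = 8.20 h⁻¹, Ea3 = 109 kJ mol⁻¹, ΔH3 = −22.0 kJ mol⁻¹)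
    target ⇌ isomer of the product A (k4 = 0.238 h⁻¹, Ea4 = 121 kJ mol⁻¹)
    starting material ⇌ target (K5 = 0.496, k5 = 13.4 h⁻¹, Ea5 = 113 kJ mol⁻¹, ΔH5 = −46.0 kJ mol⁻¹)
    target ⇌ isomer of the product B (K6 = 0.560, k6 = 0.158 h⁻¹, Ea6 = 107 kJ mol⁻¹, ΔH6 = −21.0 kJ mol⁻¹)
    (constants at 100 °C)

The first chemist goes by the forward rates. On Sunday's flask, starting material divides by its rate constants, so 62.0% of it goes to target, and target should lead.

The second chemist, whose side I take, goes by the balance. The relaxation half-lives of starting material with free target, 1.03 min, and with isomer of the product A, 0.0731 h, are short against the 2.5 h of the run. So the division by rates lasts minutes, and the pool of these forms comes to balance.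

If the forms stood equal, each would hold a third of the pool, and that is the zero of the scale. The constants move it to the balance share of isomer of the product A, its equilibrium constant over the sum of that constant, the constant of target and one: 81.1% on Sunday's.

On Friday's flask the enthalpies bring the constants to 4.48 and 0.233, so the share is 78.4%. These are shares of the pool, not of the charge, and my reckoning stops there.

The forecast also names isomer of the product A for Sunday's and isomer of the product A for Friday's, with 77% and 73% of the charge, figures lower than my shares of the pool. It holds that at the higher temperature “the exothermic equilibria shift back”.

The simulation gives isomer of the product A as leader on Sunday's with 76.6%, while target holds 7.22%. On Friday's the leader is isomer of the product A with 72.8%. The forecast stands, and the first chemist's view loses at the end of the run. That view has its region just after the start of Sunday's, where the forward rate to isomer of the product A is 0.61 of that to target.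

Held against Sunday's end, isomer of the product A over itself, starting material and free target, which is target less its part in the idle adduct, comes to 81.2%, beside the share of 81.1%. The neighbouring flask repeats Sunday's at 125 °C, where the constants become 4.11 and 0.196, and the share is 77.5%. That flask ends with 71.4% isomer of the product A and 17.3% starting material, and the same count on it gives 77.5%.

Its constants come from no measurement, and the outcome is calculated.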